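Remark on the chemistry: aldehyde 5 is taken as its commercial aqueous solution, and alkyne 3 is assumed to be used soon after it is made. The target has no stereocentre; the one stereocentre that appears on the way (C7 of 13) is racemic and is destroyed in the same step.

## Analysis of the target

Target 14, methyl 2-(3-bromo-12H-pyrido[1,2-a:3,4-b']diindol-13-yl)-2-oxoacetate, is a flat, fully aromatic pentacycle. Benzo ring A (C7b–C11a) and NH-pyrrole ring B (N12) form one indole. Bromobenzo ring E (C1–C4, C4a, C13a) and pyrrole ring D (N5, C12b, C13, C13a, C4a) form a second indole. The two are joined through C12a–C12b and bridged by the six-membered ring C (N5, C6, C7, C7a, C12a, C12b). Every problem is one of regiochemistry and oxidation level: bromine at C3 (para to C13a, meta to N5), the methyl oxalyl ketoester at C13, and a free N12–H. The sensitive groups are the aryl bromide (endangered by zerovalent palladium, hydrogenolysis and halogen–metal exchange), the α-ketoester (electrophilic ketone, cleavable ester) and the electron-rich biindole core (oxidation, acid-induced oligomerisation). The difficulty is that the obvious routes to this skeleton end with a Friedel–Crafts glyoxylation and a dehydrogenation of ring C, which are late steps that add length and put the bromide at risk. The strategy rests on a 1,3-relationship in ring D: N5 is bonded to C12b, and C12b is bonded to C13, the carbon that carries the acyl group. This N–C–C(acyl) array is what results when an acylated nitrogen adds to one carbon of an alkyne and hands its acyl group to the other, so C12b≡C13 can be an alkyne and the oxalyl group can start on N5. Ring C then only needs C6 and C7 at the aldehyde oxidation level, which an acetal side chain on N5 supplies.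

## Retrosynthetic reasoning

**14 ⇒ 12.** The first cut is the C7–C7a bond of ring C, with the C6=C7 double bond traced back to a dimethyl acetal on a two-carbon chain at N5. This gives acetal 12, a 2,2'-biindole in which ring D already carries the ketoester. Ring C is opened first because its closure needs neither metal nor oxidant: C7a is the free C3 position of the N12–H indole, the best carbon nucleophile in the molecule, and C7 arrives at the aldehyde oxidation level. Aromatisation is therefore a loss of two methoxy groups, not a dehydrogenation, which spares the C3 bromide and the ketoester. Forward, acid must ionise the acetal, C7a must attack in a six-membered closure through ether 13, and the second methoxy group must leave.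

**12 ⇒ 10.** In 12 two bonds of ring D are cut together, N5–C12b and C13–C(acyl), and the acyl group is returned to N5. The result is diaryl alkyne 10, an ortho-alkynyl N-aryl oxamate whose alkyne carbons are C12b and C13. This one cut removes ring D, turns the C12a–C12b biindole junction into a plain indole–alkyne bond, and accounts for the ketoester. It also makes the acylation of C13 regiospecific, because the acyl group is delivered from the neighbouring nitrogen and never has to choose between C13 and C7a. The forward step is an isomerisation under π-acid catalysis: N5 must add to C12b, and the oxalyl group must move from N5 to C13 through zwitterion 11.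

**10 ⇒ 9 + 3.** Alkyne 10 is cut between ring E and the alkyne carbon C13, giving aryl iodide 9 and terminal alkyne 3. The cut is made on this side because 9 carries iodine and bromine on the same ring, and the difference in oxidative-addition rate lets the iodide couple at room temperature while the C3 bromide stays. Cutting on the indole side would require a 2-haloindole, which is less stable. Alkyne 3 goes back to aldehyde 1 by a one-carbon homologation through diazoalkene 2.

**9 ⇒ 7 + 8.** The N5–C(=O) bond of oxamate 9 is cut to secondary aniline 7 and acid chloride 8. Acylation comes before the alkyne coupling for two reasons. A secondary ortho-alkynylaniline can cyclise early without any acyl transfer, and the C3 position of an indolyl alkyne would compete with nitrogen for 8.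

**7 ⇒ 4 + 5.** The N5–C6 bond of 7 is cut to aniline 4 and aldehyde 5, which are joined by reductive amination through imine 6. In 4 the amino group is meta and the iodine para to bromine, which maps onto N5, C13a and C3 of 14. The bromine position is therefore fixed by the starting material and is never introduced by substitution on the heterocycle.

## Alternatives that were turned down

**Alternative 1: ring C as the pyridine of a β-carboline (N5–C6 by azaelectrocyclisation).**
- Disconnection: ring C is made first, ring D is left for later.
- Forward key step: the O-methyl oxime A2 of a 3-vinylindol-2-yl benzyl ketone is heated. Its 1-azatriene (N5=C12b–C12a=C7a–C7=C6) closes by 6π-azaelectrocyclisation and the dihydropyridine loses methanol, giving the 1-benzyl-β-carboline A1.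
- For it: the step is thermal and metal-free, so the bromide is safe, and ring C comes out aromatic without an oxidant. On the last point it equals the chosen route, and on freedom from metals it is stronger.
- Against it: A1 still lacks ring D and the ketoester. N5–C4a would have to be made by displacing fluoride from a ring activated only by a meta bromine. A metal-catalysed N-arylation would instead engage the C–Br bond, which cannot cyclise. C13 would then still need a separate glyoxylation. The vinylindole A2 is also prone to dimerise and polymerise and takes several steps to build.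
- Comparison: the chosen route has the N5–aryl bond from the outset, as the aniline nitrogen of 4, and places the ketoester in the ring-forming step. It avoids the two hardest operations of this alternative at the price of a metal-catalysed key step.

**Alternative 2: ring B last (C7a–C7b by enamine arylation).**
- Disconnection: the N12–H indole is annulated onto a ring C ketone.
- Forward key step: the N-(2-iodophenyl) ketimine A4 is treated with Pd(OAc)2 and DABCO in DMF. Zerovalent palladium inserts into the C–I bond and the enamine tautomer is arylated at C7a, closing ring B to give A3.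
- For it: this indolisation is dependable, needs no alkyne, and produces the free N–H indole only at the end. On reliability of the key step it is probably stronger than the chosen route.
- Against it: A3 is two oxidations short of 14. The C13 side chain is an acetate that must be oxidised to the α-ketoester, and C6–C7 must be dehydrogenated, both on an electron-rich biindole next to an aryl bromide. The key step also runs hot with zerovalent palladium in the presence of the C3 bromide, and the ketone behind A4 needs its own multistep synthesis.
- Comparison: the chosen route brings every carbon to 14 at its final oxidation level in six steps. It pays for this with a less thoroughly tested key step.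

**Alternative 3: ring D by oxidative C–H cyclisation (C13–C13a).**
- Disconnection: C13–C13a, formed by C–H functionalisation of ring E.
- Forward key step: the N-(3-bromophenyl) enaminone A6 is cyclised with Pd(OAc)2 and Cu(OAc)2. The enaminone α-carbon and the ortho C–H para to bromine are joined, giving A5.
- For it: like the chosen step, it closes ring D and delivers the C13 ketoester at once, and it needs neither an iodide nor an alkyne. In atom economy on ring E it is at least as good.
- Against it: the conditions are oxidative (stoichiometric divalent copper, heat) on a substrate with a free indole N–H, and the aryl bromide meets zerovalent palladium at every turnover. Two ortho C–H sites compete and only sterics favour the one para to bromine. Ring C of A5 is still a dihydro ring, so a dehydrogenation must follow. A6 is not short to make.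
- Comparison: the chosen key step is a redox-neutral isomerisation whose regiochemistry is fixed by the position of iodine in 4, and ring C is then aromatised by elimination instead of oxidation.

Key step: step 5

## Route

Step 1
Reactants: 1 1H-indole-2-carbaldehyde
Product: 3 2-ethynyl-1H-indole, via diazoalkene 2 (not isolated)
Conditions: Bestmann–Ohira reagent, K2CO3, MeOH, 0 °C → rt
Reagents that add atoms: dimethyl (1-diazo-2-oxopropyl)phosphonate (Bestmann–Ohira reagent), COP(=O)(OC)C(=[N+]=[N-])C(C)=O
Why: Seyferth–Gilbert homologation in the Bestmann–Ohira variant: methanolysis of the acetyl group releases the diazomethylphosphonate anion, which olefinates the aldehyde to diazoalkene 2; loss of N2 with 1,2-hydrogen shift gives the terminal alkyne. The mild carbonate conditions leave the indole N–H untouched.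

Step 2
Reactants: 4 5-bromo-2-iodoaniline; 5 2,2-dimethoxyacetaldehyde
Product: 7 5-bromo-N-(2,2-dimethoxyethyl)-2-iodoaniline, via imine 6 (not isolated)
Conditions: AcOH, NaBH(OAc)3 (excess), DCE, rt
Reagents that add atoms: none
Why: Reductive amination: acid-catalysed condensation gives imine 6, which NaBH(OAc)3 reduces in preference to the aldehyde; an excess of hydride allows for the water that comes with 5. The hindered, weakly basic aniline should stop at monoalkylation, and the acetal and both aryl halides are inert to this hydride.

Step 3
Reactants: 7 5-bromo-N-(2,2-dimethoxyethyl)-2-iodoaniline; 8 methyl chlorooxoacetate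
Product: 9 methyl 2-[(5-bromo-2-iodophenyl)(2,2-dimethoxyethyl)amino]-2-oxoacetate
Conditions: Et3N, DMAP (cat.), CH2Cl2, 0 °C → rt
Reagents that add atoms: none
Why: N-acylation of a secondary aniline with a highly reactive acid chloride; the excess amine base keeps the medium free of HCl, so the acetal survives. Acylating before the alkyne is present avoids competition from an indole C3 position.

Step 4
Reactants: 9 methyl 2-[(5-bromo-2-iodophenyl)(2,2-dimethoxyethyl)amino]-2-oxoacetate; 3 2-ethynyl-1H-indole
Product: 10 methyl 2-[{5-bromo-2-[(1H-indol-2-yl)ethynyl]phenyl}(2,2-dimethoxyethyl)amino]-2-oxoacetate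
Conditions: Pd(PPh3)2Cl2 (cat.), CuI (cat.), Et3N, THF, rt
Reagents that add atoms: none
Why: Sonogashira coupling; oxidative addition to C–I is much faster than to C–Br at room temperature, so the bromide is kept. A tertiary amine base is used so that the oxamate ester is not aminolysed, and the fully substituted nitrogen cannot cyclise onto the new alkyne under these conditions.

Step 5
Reactants: 10 methyl 2-[{5-bromo-2-[(1H-indol-2-yl)ethynyl]phenyl}(2,2-dimethoxyethyl)amino]-2-oxoacetate
Product: 12 methyl 2-[6-bromo-1-(2,2-dimethoxyethyl)-2-(1H-indol-2-yl)-1H-indol-3-yl]-2-oxoacetate, via platinated N-acylindolium zwitterion 11 (not isolated)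
Conditions: PtCl2 (10 mol%), anisole, 80 °C
Reagents that add atoms: none
Why: PtCl2 acts as a π-acid on the C12b≡C13 triple bond, and the oxamate nitrogen N5 adds anti to C12b to give the N-acylindolium 11 with a C13–Pt bond. The electron-rich vinyl–platinum carbon C13 then takes the oxalyl group from N5 in a 1,3-acyl shift, which forms C13–C(=O), discharges the nitrogen and releases PtCl2. The closest known reaction type is the PtCl2-catalysed intramolecular aminoacylation of ortho-alkynyl N-acyl-N-alkylanilines to 3-acylindoles; here the migrating group is the methyl oxalyl group, whose N-bound carbonyl is more electrophilic than that of a simple amide. Ring D closes in a 5-endo-dig mode (a 4-exo attack of N5 on C13 is geometrically excluded), and no stereocentre is formed. The selectivity required is N-attack over carbonyl O-attack (6-exo at C13): the O-adduct of a tertiary amide is a cation that cannot be discharged and should revert, whereas N-attack ends irreversibly in the aromatic indole. The indol-2-yl donor on C12b stabilises positive charge at C12b in the activated alkyne, which offsets the low nucleophilicity of the oxamate nitrogen. PtCl2 does not insert into the C–Br bond, the conditions are neutral so the acetal and the free indole N–H should survive, and the indole itself cannot reach the alkyne in a ring of workable size.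

Step 6
Reactants: 12 methyl 2-[6-bromo-1-(2,2-dimethoxyethyl)-2-(1H-indol-2-yl)-1H-indol-3-yl]-2-oxoacetate
Product: 14 methyl 2-(3-bromo-12H-pyrido[1,2-a:3,4-b']diindol-13-yl)-2-oxoacetate, via cyclised methyl ether 13 (not isolated)
Conditions: TFA, CH2Cl2, 0 °C → rt
Reagents that add atoms: none
Why: Pomeranz–Fritsch-type cyclisation: acid-promoted loss of one methoxy group makes the acetal carbon C7 electrophilic, and the free indole C3 (C7a) attacks it in a 6-exo closure to give racemic ether 13; ionisation of this indol-3-ylmethyl ether and loss of a C6 proton expel the second methoxy group and aromatise ring C. Attack by N12 would give only a reversible N,O-acetal, so the system should drain to 14; anhydrous acid spares the methyl ester, and the C13 ketone is a deactivated vinylogous amide.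

## Compound list

1 | 1H-indole-2-carbaldehyde | O=Cc1cc2ccccc2[nH]1 | starting material
2 | 2-(2-diazoethenyl)-1H-indole (not isolated) | [N-]=[N+]=C=Cc1cc2ccccc2[nH]1 | intermediate
3 | 2-ethynyl-1H-indole | C#Cc1cc2ccccc2[nH]1 | intermediate
4 | 5-bromo-2-iodoaniline | Nc1cc(Br)ccc1I | starting material
5 | 2,2-dimethoxyacetaldehyde | COC(OC)C=O | starting material
6 | (E)-N-(5-bromo-2-iodophenyl)-2,2-dimethoxyethan-1-imine (not isolated) | COC(OC)/C=N/c1cc(Br)ccc1I | intermediate
7 | 5-bromo-N-(2,2-dimethoxyethyl)-2-iodoaniline | COC(OC)CNc1cc(Br)ccc1I | intermediate
8 | methyl chlorooxoacetate | COC(=O)C(Cl)=O | starting material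
9 | methyl 2-[(5-bromo-2-iodophenyl)(2,2-dimethoxyethyl)amino]-2-oxoacetate | COC(=O)C(=O)N(CC(OC)OC)c1cc(Br)ccc1I | intermediate
10 | methyl 2-[{5-bromo-2-[(1H-indol-2-yl)ethynyl]phenyl}(2,2-dimethoxyethyl)amino]-2-oxoacetate | COC(=O)C(=O)N(CC(OC)OC)c1cc(Br)ccc1C#Cc1cc2ccccc2[nH]1 | intermediate
11 | [6-bromo-1-(2,2-dimethoxyethyl)-2-(1H-indol-2-yl)-1-(2-methoxy-2-oxoacetyl)-1H-indol-1-ium-3-yl]dichloridoplatinate, zwitterion of divalent platinum (not isolated) | COC(=O)C(=O)[N+]1(CC(OC)OC)c2cc(Br)ccc2C([Pt-](Cl)Cl)=C1c1cc2ccccc2[nH]1 | intermediate
12 | methyl 2-[6-bromo-1-(2,2-dimethoxyethyl)-2-(1H-indol-2-yl)-1H-indol-3-yl]-2-oxoacetate | COC(=O)C(=O)c1c2ccc(Br)cc2n(CC(OC)OC)c1-c1cc2ccccc2[nH]1 | intermediate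
13 | methyl 2-(3-bromo-7-methoxy-7,12-dihydro-6H-pyrido[1,2-a:3,4-b']diindol-13-yl)-2-oxoacetate, racemic at C7 (not isolated) | COC(=O)C(=O)c1c2ccc(Br)cc2n2CC(OC)c3c4ccccc4[nH]c3c12 | intermediate
14 | methyl 2-(3-bromo-12H-pyrido[1,2-a:3,4-b']diindol-13-yl)-2-oxoacetate | COC(=O)C(=O)c1c2ccc(Br)cc2n2ccc3c4ccccc4[nH]c3c12 | target

## Step count and risk

Total: 6 steps. Longest linear sequence: 5 steps (4 → 7 → 9 → 10 → 12 → 14); step 1 is a one-step side branch that supplies alkyne 3.

**Step 5 (key step).** The most likely failure is slow aminoplatination, because the oxamate nitrogen is a weak nucleophile. That leaves time for the catalyst to be tied up by the indole or the dicarbonyl unit. A second failure mode is loss of the oxalyl group from 11 to a stray nucleophile before the 1,3-shift, so that ring D closes without acylation at C13. The fallback drops the acyl transfer and glyoxylates last. It sets out from 7 and returns to the route at 14.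
- Sonogashira coupling of 7 with 3 (Pd(PPh3)2Cl2, CuI, Et3N) gives 5-bromo-N-(2,2-dimethoxyethyl)-2-[(1H-indol-2-yl)ethynyl]aniline F1.
- 5-endo hydroamination with catalytic Cu(OAc)2 in hot DCE closes ring D to 6-bromo-1-(2,2-dimethoxyethyl)-1H,1'H-2,2'-biindole F2.
- TFA closes and aromatises ring C to 3-bromo-12H-pyrido[1,2-a:3,4-b']diindole F3.
- In F3, C13 is the only open pyrrole β-carbon because C7a is now a ring-fusion atom. Oxalyl chloride at 0 °C should therefore acylate C13 alone, giving 2-(3-bromo-12H-pyrido[1,2-a:3,4-b']diindol-13-yl)-2-oxoacetyl chloride F4, which is quenched in the flask with methanol to give 14.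

**Step 4.** Oxidative addition at the iodide is slowed by the bulky ortho nitrogen substituent, so oxidative homocoupling or decomposition of the electron-rich, N–H-free alkyne 3 may outrun the cross-coupling. The fallback reverses the roles of the partners. It sets out from 9 and returns at 10.
- Sonogashira coupling of 9 with ethynyltrimethylsilane gives methyl 2-[{5-bromo-2-[(trimethylsilyl)ethynyl]phenyl}(2,2-dimethoxyethyl)amino]-2-oxoacetate F5.
- Desilylation with TBAF buffered by AcOH (to protect the oxamate) gives methyl 2-[(5-bromo-2-ethynylphenyl)(2,2-dimethoxyethyl)amino]-2-oxoacetate F6.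
- A second Sonogashira coupling of the more robust aryl alkyne F6 with commercial 2-iodo-1H-indole gives 10. Alkyne 3 and step 1 are then not needed.

**Step 6.** Under strong acid the electrophilic C7 may be intercepted intermolecularly by the electron-rich biindole (oligomerisation), the reaction may stall at ether 13, or the ketoester may suffer acid-mediated cleavage. The fallback separates C–C bond formation from aromatisation and carries out the latter under basic conditions. It sets out from 12 and returns at 14.
- Acetal exchange in wet acetone with catalytic pyridinium p-toluenesulfonate gives methyl 2-[6-bromo-2-(1H-indol-2-yl)-1-(2-oxoethyl)-1H-indol-3-yl]-2-oxoacetate F7.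
- F7 should close by intramolecular hydroxyalkylation of C7a to racemic methyl 2-(3-bromo-7-hydroxy-7,12-dihydro-6H-pyrido[1,2-a:3,4-b']diindol-13-yl)-2-oxoacetate F8.
- MsCl and Et3N convert F8 into methyl 2-{3-bromo-7-[(methylsulfonyl)oxy]-7,12-dihydro-6H-pyrido[1,2-a:3,4-b']diindol-13-yl}-2-oxoacetate F9, which eliminates in the flask to 14.

**Step 2.** Condensation of the deactivated, ortho-hindered aniline with the hydrated aldehyde may be slow, so that the hydride is spent on the aldehyde, and the acetal may be partly lost in the acidic medium. The fallback forms the N–C6 bond by alkylation instead of reductive amination. It sets out from 4 and returns at 9, bypassing 7.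
- Acylation of 4 with 8 (Et3N, CH2Cl2) gives methyl 2-[(5-bromo-2-iodophenyl)amino]-2-oxoacetate F10.
- The acidic N–H of F10 is alkylated with 2-bromo-1,1-dimethoxyethane (Cs2CO3, DMF, heat) to give 9.

## Further compounds

F1 | step 5 | 5-bromo-N-(2,2-dimethoxyethyl)-2-[(1H-indol-2-yl)ethynyl]aniline | COC(OC)CNc1cc(Br)ccc1C#Cc1cc2ccccc2[nH]1
F2 | step 5 | 6-bromo-1-(2,2-dimethoxyethyl)-1H,1'H-2,2'-biindole | COC(OC)Cn1c(-c2cc3ccccc3[nH]2)cc2ccc(Br)cc21
F3 | step 5 | 3-bromo-12H-pyrido[1,2-a:3,4-b']diindole | c1c2ccc(Br)cc2n2ccc3c4ccccc4[nH]c3c12
F4 | step 5 | 2-(3-bromo-12H-pyrido[1,2-a:3,4-b']diindol-13-yl)-2-oxoacetyl chloride | O=C(Cl)C(=O)c1c2ccc(Br)cc2n2ccc3c4ccccc4[nH]c3c12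
F5 | step 4 | methyl 2-[{5-bromo-2-[(trimethylsilyl)ethynyl]phenyl}(2,2-dimethoxyethyl)amino]-2-oxoacetate | COC(=O)C(=O)N(CC(OC)OC)c1cc(Br)ccc1C#C[Si](C)(C)C
F6 | step 4 | methyl 2-[(5-bromo-2-ethynylphenyl)(2,2-dimethoxyethyl)amino]-2-oxoacetate | COC(=O)C(=O)N(CC(OC)OC)c1cc(Br)ccc1C#C
F7 | step 6 | methyl 2-[6-bromo-2-(1H-indol-2-yl)-1-(2-oxoethyl)-1H-indol-3-yl]-2-oxoacetate | COC(=O)C(=O)c1c2ccc(Br)cc2n(CC=O)c1-c1cc2ccccc2[nH]1
F8 | step 6 | methyl 2-(3-bromo-7-hydroxy-7,12-dihydro-6H-pyrido[1,2-a:3,4-b']diindol-13-yl)-2-oxoacetate (racemic) | COC(=O)C(=O)c1c2ccc(Br)cc2n2CC(O)c3c4ccccc4[nH]c3c12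
F9 | step 6 | methyl 2-{3-bromo-7-[(methylsulfonyl)oxy]-7,12-dihydro-6H-pyrido[1,2-a:3,4-b']diindol-13-yl}-2-oxoacetate (racemic) | COC(=O)C(=O)c1c2ccc(Br)cc2n2CC(OS(C)(=O)=O)c3c4ccccc4[nH]c3c12
F10 | step 2 | methyl 2-[(5-bromo-2-iodophenyl)amino]-2-oxoacetate | COC(=O)C(=O)Nc1cc(Br)ccc1I
A1 | alternative 1 | 1-(4-bromo-2-fluorobenzyl)-9H-pyrido[3,4-b]indole | Fc1cc(Br)ccc1Cc1nccc2c3ccccc3[nH]c12
A2 | alternative 1 | 2-(4-bromo-2-fluorophenyl)-1-(3-ethenyl-1H-indol-2-yl)ethan-1-one O-methyl oxime (oxime geometry not defined) | CON=C(Cc1ccc(Br)cc1F)c1[nH]c2ccccc2c1C=C
A3 | alternative 2 | methyl 2-(3-bromo-7,12-dihydro-6H-pyrido[1,2-a:3,4-b']diindol-13-yl)acetate | COC(=O)Cc1c2ccc(Br)cc2n2CCc3c4ccccc4[nH]c3c12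
A4 | alternative 2 | methyl 2-{3-bromo-9-[(2-iodophenyl)imino]-6,7,8,9-tetrahydropyrido[1,2-a]indol-10-yl}acetate (imine geometry not defined) | COC(=O)Cc1c2ccc(Br)cc2n2CCCC(=Nc3ccccc3I)c12
A5 | alternative 3 | methyl 2-(3-bromo-7,12-dihydro-6H-pyrido[1,2-a:3,4-b']diindol-13-yl)-2-oxoacetate | COC(=O)C(=O)c1c2ccc(Br)cc2n2CCc3c4ccccc4[nH]c3c12
A6 | alternative 3 | methyl 3-[2-(3-bromophenyl)-2,3,4,9-tetrahydro-1H-pyrido[3,4-b]indol-1-ylidene]-2-oxopropanoate (alkene geometry not defined) | COC(=O)C(=O)C=C1N(c2cccc(Br)c2)CCc2c3ccccc3[nH]c12
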